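Readings and results were generated by integration with constants of no real substance; noise was put on by code.

Amounts first: each J that enters G gives one E and one Q, so each E costs one J and one G.

| flask | G | J | Q | remark | time |
|---|---|---|---|---|---|
| Saturday's | 30 mM | 0.50 equiv | 0.50 equiv | run made earlier |  |
| red | 20 mM | 0.500 equiv | 0.500 equiv |  | 20 min |
| teal | 20 mM | 0.800 equiv | 0.500 equiv |  | 20 min |
| amber | 20 mM | 1.50 equiv | 0.500 equiv |  | 20 min |

Saturday's run (percent of the G charged)

| time / min | E / % | L / % |
|---|---|---|
| 0.200 | 3 | 0 |
| 0.667 | 16 | 0 |
| 1.00 | 20 | 1 |
| 1.50 | 24 | 1 |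
| 2.50 | 32 | 1 |
| 3.00 | 33 | 0 |
| 4.00 | 39 | 0 |

(each reading ± 1.5 percentage points)

- no earlier run changes the charge of J; that part of a forecast is a guess
- no earlier run changes the charge of Q; that part of a forecast is a guess

1. E at the end, in percent of the G charged, for each flask in turn (red, teal, amber)

I read the rate from Saturday's last reading. For G and J meeting one to one, with J charged at 0.50 equiv, and x the fraction of G turned into E, the integrated law is

ln[(1 − x)/(1 − 2x)] = p·t

Here p is what I call the pace, the pseudo-first-order rate constant k[J] at Saturday's charged [J]:

p = 0.255 min⁻¹

This is a reading and carries the scatter of E. I leave Q out of it, since no run varies Q. The pace scales with [J], so each flask gets a half-life of G at its charged [J], and these are the rungs of my ladder, fastest first: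

amber: 1.36 min

teal: 2.55 min

red: 4.08 min

The next rung has no number. On Saturday L reads 1% at 1.00 min, beside 20% of E, so further exchange lies lower on the ladder. The last rung is the asked time, 20 min, which is 4.90 of red's half-lives.

So I take the first exchange as finished by then and reckon with the J it leaves free. J is the limiting reagent in red and teal, so their charges, 0.500 equiv and 0.800 equiv, are ceilings on E, and Saturday does not tell me how far below them E ends. Amber, at 1.50 equiv, has J beyond one per G, and that J goes on to E, so E stays short of full conversion by an amount Saturday cannot give me.

The forecast gives 46%, 65% and 82%, and warns “the ranges are wide”.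

The flasks give 44.8% in red, 62.2% in teal and 70.4% in amber.

    Q + G → X (k = 0.0250 L mol⁻¹ s⁻¹)
    D + J → Q + Z (k = 0.600 L mol⁻¹ s⁻¹)
    Z + J → Q + L (k = 0.990 L mol⁻¹ s⁻¹)
    E + J → Q + D (k = 0.0290 L mol⁻¹ s⁻¹)
    G + J → Q + E (k = 0.310 L mol⁻¹ s⁻¹)

In teal, my 2.55 min stands beside the simulated half-life of G of 2.3 min at the charged amounts. The half-life of E by E + J is 25 min, ten times longer. That difference between the rate constants of the steps that take up J is the main reason teal holds 62.2% of E, and the same teal run without the difference holds 33.7%.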